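The constants used here are those of an exercise; what happens was integrated by code.

We start from the amounts: 1.65 mM of catalyst turns over 0.50 M of substrate, with 0.650 M of reagent beside it.

all flasks: substrate 0.50 M; reagent 1.30 equiv; catalyst 0.33 mol%; time 8.0 h
- green: temperature 55 °C
- violet: temperature 25 °C
- ochre: temperature −35 °C
- teal: temperature −5 °C

    substrate + catalyst ⇌ catalyst + intermediate (K1 = 5.15, k1 = 401 M⁻¹ h⁻¹, Ea1 = 46.0 kJ mol⁻¹, ΔH1 = 26.0 kJ mol⁻¹)
    reagent + catalyst + intermediate → catalyst + product (k2 = 297 M⁻² h⁻¹, Ea2 = 56.0 kJ mol⁻¹)
    crystals ⇌ product, rate k3*(cs3 - [product]) while solid is left; crystals form when [product] > cs3 (cs3 = 39 mM, k3 = 4.05 h⁻¹)
    (constants at 25 °C)

- what is said of product includes crystals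
- crystals is a solid; its amount is given per volume of the solution
- all constants are for 25 °C and move with temperature by the activation energies and enthalpies

- the flask that comes out highest in amount of product, in percent of the substrate charged, or "all alike" when all lie within 1.5 percentage points (green / violet / ochre / teal / all alike)
- product at the end, in percent of the substrate charged, green
- product at the end, in percent of the substrate charged, violet
- product at the end, in percent of the substrate charged, ochre
- product at the end, in percent of the substrate charged, teal

Crystals count as product, and the steps that make product take no product in, so we reckon the total. We count lifetimes. The first count is the forward constant of the first step times c(catalyst) times the time: the lifetimes of substrate on its way to intermediate. The second is the constant of the second step times c(reagent), c(catalyst) and the time: the lifetimes of intermediate on its way to product. At 25 °C they are 5.29 and 2.55.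

While both counts are small, intermediate grows in a straight line up to a share equal to the first count. Its mean is then half of that, and the second count of this mean goes on to product. So we name the run number, half the product of the two counts: while both counts are small, the share of substrate turned to product. For violet it is 6.74. Both activation energies scale it, giving 290 in green, 6.76 % in teal and 0.0212 % in ochre.

Was one number enough? In ochre, yes: the first count of 0.0494 lies below the equilibrium constant of the first step in ochre, 0.367, so we neglect the way back and read 0.0212 % directly. In teal the first count is 0.664, larger than in ochre, so the line bends and we expect less than 6.76 %. Above one the number stops being a share. We expect green highest and nearly finished, with substrate as the limiting reagent. For violet, with a run number of 6.74, above one, we give no figure.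

The forecast names green, with 99.3 % in green, 67 % in violet, 4.3 % in teal and 0.02 % in ochre, holding that the outcome is “set by the catalysed steps, which speed up steeply with temperature”. It gives violet a figure where our reckoning gives none.

The simulation gives 99.6 % in green, 67.1 % in violet, 4.47 % in teal and 0.0199 % in ochre, with green highest. In ochre at 3.82 h, intermediate has a half-life of 27 d toward product, longer than the 110 h of substrate by the forward step alone, and at the end 4.49 % of intermediate stands beside 0.0199 % of product. The ochre run number of 0.0212 % lies near that product, and a repeat of ochre at −20 °C, with a run number of 0.449 %, gives 0.384 %.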